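**Retrosynthetic overview**

- Target 23 is opened back to β,γ-epoxy ketone 22 (E1cB opening), then to β,γ-enone 21 (the C5 hydroxyl directs epoxidation of C3=C4 and so sets C4), then to conjugated enone 19 and its silyl ether 18 (deconjugation).
- Key disconnection: 18 comes from cyclobutanone 16 and acetylene 17 by nickel-catalysed insertion, which makes C1–C2 and C3–C4 and cuts one enantiotopic C(O)–CH2 bond.
- Feature the strategy rests on: in the cyclohexenone ring, C5 (the fully substituted carbinol carbon carrying the C17 chain) lies 1,3 to the C1 carbonyl between C4 and C6, exactly as C3 does in a cyclobutanone, and C2=C3 is unsubstituted, so it can come from acetylene.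
- 16 comes from a dichloroketene [2+2] with silyl enol ether 12 of methyl ketone 10; 10 comes from a C17 Grignard reagent and a Weinreb amide; the C17 chain comes from a C6 + C11 sp3–sp3 coupling.
- Ring order: the four-membered ring (step 6) is expanded to the six-membered ring (step 8); the epoxide of step 11 is transient.

Key step: step 8

Remark: ring positions are numbered as in the target (C1 carbonyl, C2=C3, C4 secondary carbinol, C5 tertiary carbinol, C6 methylene), and the chiral ligand of step 8 is assumed to be accessible in both antipodes, the one that leads to (R)-18 being used.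

**Route**

Step 1
Reactants: 1 (E)-hex-3-en-1-ol
Product: 2 (E)-1-bromohex-3-ene
Conditions: CBr4, PPh3, CH2Cl2, 0 °C
Reagents that add atoms: carbon tetrabromide, BrC(Br)(Br)Br
Why: Appel reaction, in which the primary homoallylic alcohol should be displaced by bromide in an SN2 manner through its alkoxyphosphonium salt without touching the (E)-alkene.

Step 2
Reactants: 2 (E)-1-bromohex-3-ene; 3 11-bromoundecan-1-ol
Product: 6 (E)-heptadec-14-en-1-ol, via (E)-hex-3-enylmagnesium bromide 4 (not isolated), via chloromagnesium 11-bromoundecan-1-olate 5 (not isolated)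
Conditions: 2, Mg, THF, rt; separately 3, MeMgCl (1 equiv), THF, −20 °C; combined, Li2CuCl4 (3 mol %), THF, −20 °C → rt; aq. NH4Cl
Reagents that add atoms: none
Why: Copper-catalysed alkyl–alkyl cross-coupling of a Grignard reagent with a primary alkyl bromide, in which the hydroxyl of 3 is masked in the flask as its magnesium alkoxide and the homoallylic Grignard reagent, used cold and soon after it is made, should keep its (E) geometry.

Step 3
Reactants: 6 (E)-heptadec-14-en-1-ol
Product: 7 (E)-17-bromoheptadec-3-ene
Conditions: CBr4, PPh3, CH2Cl2, 0 °C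
Reagents that add atoms: carbon tetrabromide, BrC(Br)(Br)Br
Why: Appel reaction on an unhindered primary alcohol, which should give the bromide cleanly and leave the remote alkene alone.

Step 4
Reactants: 7 (E)-17-bromoheptadec-3-ene; 8 N-methoxy-N-methylacetamide
Product: 10 (E)-nonadec-16-en-2-one, via (E)-heptadec-14-enylmagnesium bromide 9 (not isolated)
Conditions: Mg, THF, 40 °C; then 8, THF, 0 °C; aq. NH4Cl
Reagents that add atoms: none
Why: Weinreb ketone synthesis, in which the magnesium-chelated tetrahedral adduct survives until work-up, so the Grignard reagent should add only once and give the methyl ketone without tertiary alcohol.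

Step 5
Reactants: 10 (E)-nonadec-16-en-2-one
Product: 12 tert-butyldimethyl{[(E)-nonadeca-1,16-dien-2-yl]oxy}silane, via lithium enolate 11 (not isolated)
Conditions: LiN(iPr)2, THF, −78 °C; then t-BuMe2SiCl, DMPU, −78 → 0 °C
Reagents that add atoms: tert-butyldimethylsilyl chloride, CC(C)(C)[Si](C)(C)Cl
Why: Kinetic enolisation and O-silylation, in which the hindered amide base at −78 °C should remove a methyl proton in preference and the lithium enolate is trapped on oxygen as the 1,1-disubstituted silyl enol ether (any internal isomer is removed at the cyclobutanone stage).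

Step 6
Reactants: 12 tert-butyldimethyl{[(E)-nonadeca-1,16-dien-2-yl]oxy}silane; 13 trichloroacetyl chloride
Product: 15 3-(tert-butyldimethylsilyloxy)-2,2-dichloro-3-[(E)-heptadec-14-enyl]cyclobutan-1-one (racemic), via dichloroketene 14 (not isolated)
Conditions: Zn–Cu couple, Et2O/DME, rt, 13 (1.3 equiv) added slowly
Reagents that add atoms: none
Why: Thermal ketene–alkene [2+2] cycloaddition, in which dichloroketene made by zinc dechlorination of 13 should add to the electron-rich enol ether much faster than to the remote trans-alkene, the CH2 terminus bonding to the ketene carbonyl carbon so that the silyloxy carbon becomes C3 of the cyclobutanone.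

Step 7
Reactants: 15 3-(tert-butyldimethylsilyloxy)-2,2-dichloro-3-[(E)-heptadec-14-enyl]cyclobutan-1-one
Product: 16 3-(tert-butyldimethylsilyloxy)-3-[(E)-heptadec-14-enyl]cyclobutan-1-one
Conditions: Zn, NH4Cl, MeOH, rt
Reagents that add atoms: none
Why: Reductive dechlorination of an α,α-dichloroketone by zinc under buffered conditions, which should spare the tertiary silyl ether, the ring and the alkene and gives the achiral, Cs-symmetric cyclobutanone whose two C(O)–CH2 bonds are enantiotopic.

Step 8
Reactants: 16 3-(tert-butyldimethylsilyloxy)-3-[(E)-heptadec-14-enyl]cyclobutan-1-one; 17 acetylene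
Product: 18 (R)-5-(tert-butyldimethylsilyloxy)-5-[(E)-heptadec-14-enyl]cyclohex-2-en-1-one
Conditions: Ni(cod)2 (10 mol %), chiral monodentate phosphoramidite L* (TADDOL-derived, 20 mol %), acetylene (about 1.5 equiv, fed slowly as a dilute solution), toluene, 60 °C
Reagents that add atoms: none
Why: Proposed new method: zerovalent nickel should couple the strained carbonyl of 16 with acetylene by oxidative cyclisation to an oxanickelacyclopentene spiro-fused to the four-membered ring (new C1–C2 bond), β-carbon elimination then cuts one of the two enantiotopic C(O)–CH2 bonds with release of ring strain to give a seven-membered nickelacycle, and C(sp2)–C(sp3) reductive elimination makes C3–C4 and frees the catalyst. The closest known reaction type is the Ni(cod)2/trialkylphosphine-catalysed formal [4+2] insertion of internal alkynes into 3-substituted cyclobutanones; the use of acetylene itself and an enantioselective intermolecular variant go beyond it. The six-membered ring is closed by two-atom expansion of the four-membered ring, the ring-closing bond (C3–C4) arising by reductive elimination from the metallacycle and not by cyclisation of an open chain. The one new stereocentre, C5, is controlled by the chiral ligand on nickel, which selects the acyl–CH2 bond that is cut in the Cs-symmetric ketone. The step needs chemoselectivity for acetylene over the remote (E)-alkene, which as a 1,2-dialkyl olefin binds zerovalent nickel far more weakly, and over acetylene oligomerisation, which is held back by feeding acetylene slowly into an excess of the ketone. It also needs reductive elimination to outrun β-silyloxy elimination from the C4–nickel species, for which the substrate offers a bulky, weakly coordinating silyl ether and a quaternary C5 without β-hydrogen, and the ligand is chosen bulky to speed C–C reductive elimination.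

Step 9
Reactants: 18 (R)-5-(tert-butyldimethylsilyloxy)-5-[(E)-heptadec-14-enyl]cyclohex-2-en-1-one
Product: 19 (R)-5-[(E)-heptadec-14-enyl]-5-hydroxycyclohex-2-en-1-one
Conditions: aq. HF (48 %), MeCN, 0 °C → rt
Reagents that add atoms: none
Why: Fluoride-driven desilylation under acidic, non-enolising conditions, which should free the tertiary alcohol without the E1cB loss of the β-oxygen that a basic fluoride source could trigger.

Step 10
Reactants: 19 (R)-5-[(E)-heptadec-14-enyl]-5-hydroxycyclohex-2-en-1-one
Product: 21 (S)-5-[(E)-heptadec-14-enyl]-5-hydroxycyclohex-3-en-1-one, via dipotassium alkoxide dienolate 20 (not isolated)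
Conditions: KN(SiMe3)2 (3 equiv), THF, −78 °C, 19 added slowly, then −20 °C; cannulated into AcOH/THF, −78 °C
Reagents that add atoms: none
Why: Deconjugation of an enone by kinetic protonation of its extended dienolate, in which the alkoxide–enolate dianion can neither expel oxide nor undergo retro-aldol cleavage, amine-mediated proton transfer should move it to the more delocalised linear (O1–C2–C4) dienolate 20, and fast protonation at C2 gives the β,γ-enone with C5 untouched (the descriptor changes only because C4 now outranks C6).

Step 11
Reactants: 21 (S)-5-[(E)-heptadec-14-enyl]-5-hydroxycyclohex-3-en-1-one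
Product: 22 (1R,5S,6R)-5-[(E)-heptadec-14-enyl]-5-hydroxy-7-oxabicyclo[4.1.0]heptan-3-one
Conditions: crude 21, VO(acac)2 (5 mol %), t-BuOOH (anhydrous, in decane), CH2Cl2, 0 °C
Reagents that add atoms: tert-butyl hydroperoxide, CC(C)(C)OO
Why: Hydroxyl-directed vanadium-catalysed epoxidation of an allylic alcohol, in which the tertiary C5 hydroxyl binds the vanadium alkylperoxide and delivers oxygen to the face of C3=C4 on its own side, fixing the C4–O bond cis to the C5 hydroxyl, while the isolated chain alkene and any conjugated enone 19 carried over should not react.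

Step 12
Reactants: 22 (1R,5S,6R)-5-[(E)-heptadec-14-enyl]-5-hydroxy-7-oxabicyclo[4.1.0]heptan-3-one
Product: 23 (4R,5S)-5-[(E)-heptadec-14-enyl]-4,5-dihydroxycyclohex-2-en-1-one
Conditions: Et3N (0.2 equiv), CH2Cl2, 0 °C → rt
Reagents that add atoms: none
Why: Base-induced E1cB opening of a β,γ-epoxy ketone, in which enolisation at C2 expels the epoxide oxygen from C3 to give the conjugated enone while the C4–O bond, and with it the (4R) configuration set in step 11, is not touched.

**Compound list**

1 | (E)-hex-3-en-1-ol | CC/C=C/CCO | starting material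
2 | (E)-1-bromohex-3-ene | CC/C=C/CCBr | intermediate
3 | 11-bromoundecan-1-ol | OCCCCCCCCCCCBr | starting material
4 | (E)-hex-3-enylmagnesium bromide | CC/C=C/CC[Mg]Br | intermediate
5 | chloromagnesium 11-bromoundecan-1-olate | BrCCCCCCCCCCCO[Mg]Cl | intermediate
6 | (E)-heptadec-14-en-1-ol | CC/C=C/CCCCCCCCCCCCCO | intermediate
7 | (E)-17-bromoheptadec-3-ene | CC/C=C/CCCCCCCCCCCCCBr | intermediate
8 | N-methoxy-N-methylacetamide | CON(C)C(C)=O | starting material
9 | (E)-heptadec-14-enylmagnesium bromide | CC/C=C/CCCCCCCCCCCCC[Mg]Br | intermediate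
10 | (E)-nonadec-16-en-2-one | CC/C=C/CCCCCCCCCCCCCC(C)=O | intermediate
11 | lithium (E)-nonadeca-1,16-dien-2-olate | CC/C=C/CCCCCCCCCCCCCC(=C)O[Li] | intermediate
12 | tert-butyldimethyl{[(E)-nonadeca-1,16-dien-2-yl]oxy}silane | CC/C=C/CCCCCCCCCCCCCC(=C)O[Si](C)(C)C(C)(C)C | intermediate
13 | trichloroacetyl chloride | O=C(Cl)C(Cl)(Cl)Cl | starting material
14 | dichloroketene | O=C=C(Cl)Cl | intermediate
15 | 3-(tert-butyldimethylsilyloxy)-2,2-dichloro-3-[(E)-heptadec-14-enyl]cyclobutan-1-one (racemic) | CC/C=C/CCCCCCCCCCCCCC1(O[Si](C)(C)C(C)(C)C)CC(=O)C1(Cl)Cl | intermediate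
16 | 3-(tert-butyldimethylsilyloxy)-3-[(E)-heptadec-14-enyl]cyclobutan-1-one | CC/C=C/CCCCCCCCCCCCCC1(O[Si](C)(C)C(C)(C)C)CC(=O)C1 | intermediate
17 | acetylene | C#C | starting material
18 | (R)-5-(tert-butyldimethylsilyloxy)-5-[(E)-heptadec-14-enyl]cyclohex-2-en-1-one | CC/C=C/CCCCCCCCCCCCC[C@]1(O[Si](C)(C)C(C)(C)C)CC(=O)C=CC1 | intermediate
19 | (R)-5-[(E)-heptadec-14-enyl]-5-hydroxycyclohex-2-en-1-one | CC/C=C/CCCCCCCCCCCCC[C@]1(O)CC(=O)C=CC1 | intermediate
20 | dipotassium (S)-5-[(E)-heptadec-14-enyl]cyclohexa-1,3-diene-1,5-diolate | CC/C=C/CCCCCCCCCCCCC[C@]1([O-])CC([O-])=CC=C1.[K+].[K+] | intermediate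
21 | (S)-5-[(E)-heptadec-14-enyl]-5-hydroxycyclohex-3-en-1-one | CC/C=C/CCCCCCCCCCCCC[C@]1(O)CC(=O)CC=C1 | intermediate
22 | (1R,5S,6R)-5-[(E)-heptadec-14-enyl]-5-hydroxy-7-oxabicyclo[4.1.0]heptan-3-one | CC/C=C/CCCCCCCCCCCCC[C@]1(O)CC(=O)C[C@H]2O[C@@H]12 | intermediate
23 | (4R,5S)-5-[(E)-heptadec-14-enyl]-4,5-dihydroxycyclohex-2-en-1-one | CC/C=C/CCCCCCCCCCCCC[C@]1(O)CC(=O)C=C[C@H]1O | target

**Step count and risks**

Total step count: 12. Longest linear sequence: 12 steps (from 1 to 23).

Steps most likely to fail:

1. Step 8 (proposed new method). Acetylene may oligomerise or cyclotrimerise on nickel faster than it couples with the ketone; the alkyl–nickel intermediate may open the ring by β-silyloxy elimination; and the ligand may discriminate poorly between the two enantiotopic acyl–CH2 bonds. The fallback uses known chemistry only, gives up the cyclobutanone and sets C5 by asymmetric conjugate borylation. It sets out from bromide 7. Its Grignard reagent 9 is added to 3-ethoxycyclohex-2-en-1-one (CCOC1=CC(=O)CCC1) and the adduct is hydrolysed with dilute HCl (Stork–Danheiser enone synthesis) to 3-[(E)-heptadec-14-enyl]cyclohex-2-en-1-one F1. Copper-catalysed enantioselective conjugate borylation with bis(pinacolato)diboron (CuPF6(MeCN)4, LiOtBu, a chiral bisphosphine of the QuinoxP* type, DMSO, rt) should give the tertiary boronate (S)-3-[(E)-heptadec-14-enyl]-3-(4,4,5,5-tetramethyl-1,3,2-dioxaborolan-2-yl)cyclohexan-1-one F2, the ligand antipode being chosen for this configuration. Oxidation with NaBO3·4H2O in THF/water replaces boron by oxygen with retention and gives (R)-3-[(E)-heptadec-14-enyl]-3-hydroxycyclohexan-1-one F3. Silylation (t-BuMe2SiOTf, 2,6-lutidine, CH2Cl2, −78 °C) gives (R)-3-(tert-butyldimethylsilyloxy)-3-[(E)-heptadec-14-enyl]cyclohexan-1-one F4. Kinetic enolisation away from the quaternary carbon (LiN(iPr)2, THF, −78 °C, then Me3SiCl) gives (R)-tert-butyl{1-[(E)-heptadec-14-enyl]-3-(trimethylsilyloxy)cyclohex-3-en-1-yloxy}dimethylsilane F5. Saegusa–Ito oxidation (Pd(OAc)2, MeCN, rt) then introduces the C2=C3 double bond, and the route is rejoined at enone 18.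

2. Step 10. Proton-transfer equilibration may stay incomplete, so that the quench returns conjugated enone 19 (which step 11 leaves unchanged and which can be recycled); the potassium alkoxide may also open the ring by retro-aldol cleavage before the ketone is enolised, which would erode the C5 configuration. The fallback keeps the oxygen silylated during deconjugation, so that no free aldolate can form, and removes the silyl group afterwards. It sets out from silyl ether 18, which is equilibrated briefly to its potassium dienolate with KOtBu in t-BuOH/THF at −20 °C and quenched inversely into cold aqueous acetic acid to give (S)-5-(tert-butyldimethylsilyloxy)-5-[(E)-heptadec-14-enyl]cyclohex-3-en-1-one F6. Desilylation with HF·pyridine buffered with pyridine (THF, 0 °C) then gives 21, where the route is rejoined. Its own hazard is β-silyloxy elimination from the dienolate, which is why it is the second choice.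

3. Step 6. Zinc chloride may strip the silyl group and open the donor–acceptor cyclobutanone; dichloroketene may also add to the chain alkene; and the internal enol ether isomer from step 5 may be carried through. The fallback buys the four-membered ring instead of building it. It sets out from bromide 7, whose Grignard reagent 9 is added (CeCl3, THF, −78 °C) to commercially available 3-(benzyloxy)cyclobutan-1-one (O=C1CC(OCc2ccccc2)C1) to give 3-(benzyloxy)-1-[(E)-heptadec-14-enyl]cyclobutan-1-ol F7 as a cis/trans mixture that need not be separated. Silylation (t-BuMe2SiOTf, 2,6-lutidine, CH2Cl2) gives {[3-(benzyloxy)-1-[(E)-heptadec-14-enyl]cyclobutyl]oxy}(tert-butyl)dimethylsilane F8. Reductive debenzylation with lithium 4,4′-di-tert-butylbiphenylide (THF, −78 °C), which spares the alkene and the silyl ether, gives 3-(tert-butyldimethylsilyloxy)-3-[(E)-heptadec-14-enyl]cyclobutan-1-ol F9, and Dess–Martin oxidation returns the route to cyclobutanone 16.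

**Further compounds**

F1 | step 8 | 3-[(E)-heptadec-14-enyl]cyclohex-2-en-1-one | CC/C=C/CCCCCCCCCCCCCC1=CC(=O)CCC1
F2 | step 8 | (S)-3-[(E)-heptadec-14-enyl]-3-(4,4,5,5-tetramethyl-1,3,2-dioxaborolan-2-yl)cyclohexan-1-one | CC/C=C/CCCCCCCCCCCCC[C@]1(B2OC(C)(C)C(C)(C)O2)CC(=O)CCC1
F3 | step 8 | (R)-3-[(E)-heptadec-14-enyl]-3-hydroxycyclohexan-1-one | CC/C=C/CCCCCCCCCCCCC[C@]1(O)CC(=O)CCC1
F4 | step 8 | (R)-3-(tert-butyldimethylsilyloxy)-3-[(E)-heptadec-14-enyl]cyclohexan-1-one | CC/C=C/CCCCCCCCCCCCC[C@]1(O[Si](C)(C)C(C)(C)C)CC(=O)CCC1
F5 | step 8 | (R)-tert-butyl{1-[(E)-heptadec-14-enyl]-3-(trimethylsilyloxy)cyclohex-3-en-1-yloxy}dimethylsilane | CC/C=C/CCCCCCCCCCCCC[C@]1(O[Si](C)(C)C(C)(C)C)CC(O[Si](C)(C)C)=CCC1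
F6 | step 10 | (S)-5-(tert-butyldimethylsilyloxy)-5-[(E)-heptadec-14-enyl]cyclohex-3-en-1-one | CC/C=C/CCCCCCCCCCCCC[C@]1(O[Si](C)(C)C(C)(C)C)CC(=O)CC=C1
F7 | step 6 | 3-(benzyloxy)-1-[(E)-heptadec-14-enyl]cyclobutan-1-ol (cis/trans mixture) | CC/C=C/CCCCCCCCCCCCCC1(O)CC(OCc2ccccc2)C1
F8 | step 6 | {[3-(benzyloxy)-1-[(E)-heptadec-14-enyl]cyclobutyl]oxy}(tert-butyl)dimethylsilane (cis/trans mixture) | CC/C=C/CCCCCCCCCCCCCC1(O[Si](C)(C)C(C)(C)C)CC(OCc2ccccc2)C1
F9 | step 6 | 3-(tert-butyldimethylsilyloxy)-3-[(E)-heptadec-14-enyl]cyclobutan-1-ol (cis/trans mixture) | CC/C=C/CCCCCCCCCCCCCC1(O[Si](C)(C)C(C)(C)C)CC(O)C1
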